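**Plan**

- Cuts, in retrosynthetic order: the interflavan bond C4(second unit)–C8(galloylated unit), the gallate ester, then in ring C of the galloylated unit O1–C2 and C2–C1', then C8a–O1, then C4–C4a and the C3=C4 enone bond; the upper dimer is cut at its own C4–C8 bond.
- Enabling feature: in ring C of the galloylated unit, O1 lies between ring-A carbon C8a and C2, so without O1 the atoms C8a–C2–C3–C4–C4a are the five-membered ring of a 3-arylindan-1-one (flavan C2 = indanone C1, flavan C4 = indanone C3, bearing C8 of epicatechin).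
- Forward order: epicatechin-8-carbaldehyde and a 2'-bromoacetophenone give a chalcone; reductive Heck closes the indanone; oxygen insertion expands it to the dihydrocoumarin; hydroxylation, aryl ketone formation, reduction and Mitsunobu closure rebuild ring C with ring B; galloylation, coupling with a bromine-capped epigallocatechin dimer and hydrogenolysis finish.
- Stereochemistry: the epicatechin (EC) and epigallocatechin (EGC) units come from the chiral pool; C4 of the galloylated unit from the chiral palladium catalyst; C3 from enolate hydroxylation anti to the C4 aryl group; C2 from chelation-controlled reduction followed by SN2 inversion; both new 4β bonds from attack anti to the α-oriented 2-aryl and 3-oxygen groups of 2,3-cis flavan-4-yl cations.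

Key step: step 8

Remark: for the hindered substrate of step 7 the sense of induction of the bisphosphine cannot be assigned safely in advance; both antipodes are to be run and the one giving the 3R indanone kept (written below as (R)). Bn = benzyl; compounds 1, 7, 15, 22 and 24 are purchased.

**Route**

Step 1
Reactants: 1 (−)-epicatechin
Product: 2 5,7,3',4'-tetra-O-benzyl-(−)-epicatechin
Conditions: BnBr, K2CO3, DMF, 0 °C → rt
Reagents that add atoms: benzyl bromide, BrCc1ccccc1
Why: Williamson etherification in which K2CO3 ionises only the four phenols, so the secondary 3-OH stays free and the (2R,3R) centres are untouched.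

Step 2
Reactants: 2 5,7,3',4'-tetra-O-benzyl-(−)-epicatechin
Product: 3 3,5,7,3',4'-penta-O-benzyl-(−)-epicatechin
Conditions: NaH, BnBr, n-Bu4NI (cat.), THF/DMF, 0 °C → rt
Reagents that add atoms: benzyl bromide, BrCc1ccccc1
Why: Williamson etherification of the secondary alkoxide; the O3 benzyl ether keeps this hydroxyl out of the later organolithium, Mitsunobu and acylation steps and is removed in the final hydrogenolysis.

Step 3
Reactants: 3 3,5,7,3',4'-penta-O-benzyl-(−)-epicatechin
Product: 4 8-bromo-3,5,7,3',4'-penta-O-benzylepicatechin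
Conditions: NBS, CH2Cl2, −78 → 0 °C
Reagents that add atoms: N-bromosuccinimide, O=C1CCC(=O)N1Br
Why: Electrophilic aromatic bromination at C8 of ring A (ortho to O1 and 7-OBn, para to 5-OBn), the accessible activated position, since C6 lies between two benzyloxy groups; this is the usual regiochemistry of benzylated flavan-3-ols.

Step 4
Reactants: 4 8-bromo-3,5,7,3',4'-penta-O-benzylepicatechin
Product: 6 3,5,7,3',4'-penta-O-benzylepicatechin-8-carbaldehyde, via 8-lithio-penta-O-benzylepicatechin 5 (not isolated)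
Conditions: n-BuLi, THF, −78 °C; DMF, −78 → 0 °C; AcOH/H2O
Reagents that add atoms: N,N-dimethylformamide, CN(C)C=O; n-butyllithium, [Li]CCCC (lithium of 5 only)
Why: Bromine–lithium exchange followed by formylation of the aryllithium with DMF puts on C8 the carbon that becomes C4 of the galloylated unit.

Step 5
Reactants: 7 3',5'-bis(benzyloxy)acetophenone
Product: 8 2'-bromo-3',5'-bis(benzyloxy)acetophenone
Conditions: NBS, MeCN, 0 °C → rt
Reagents that add atoms: N-bromosuccinimide, O=C1CCC(=O)N1Br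
Why: Electrophilic aromatic bromination goes ortho to the acetyl group and para to a benzyloxy group rather than to the hindered position between the two ethers, and without acid the methyl ketone is not brominated.

Step 6
Reactants: 6 3,5,7,3',4'-penta-O-benzylepicatechin-8-carbaldehyde; 8 2'-bromo-3',5'-bis(benzyloxy)acetophenone
Product: 9 (E)-1-[2-bromo-3,5-bis(benzyloxy)phenyl]-3-(3,5,7,3',4'-penta-O-benzylepicatechin-8-yl)prop-2-en-1-one
Conditions: KOH (50% aq.), EtOH/THF, rt → 45 °C
Reagents that add atoms: none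
Why: Claisen–Schmidt condensation of the methyl ketone enolate with the non-enolisable aldehyde, with dehydration to the conjugated E-enone.

Step 7
Reactants: 9 the 2'-bromochalcone
Product: 10 (3R)-4,6-bis(benzyloxy)-3-(3,5,7,3',4'-penta-O-benzylepicatechin-8-yl)indan-1-one
Conditions: Pd(OAc)2 (10 mol %), (R)-3,5-Xyl-MeO-BIPHEP (12 mol %), HCO2Na, DMF, 80 °C
Reagents that add atoms: none
Why: Asymmetric intramolecular reductive Heck reaction of a 2'-halochalcone: the arylpalladium bromide adds to the enone in a formal 5-endo sense to form C3–C3a, the palladium enolate is protonated and formate regenerates zerovalent palladium, while the bisphosphine selects the enone face in the C–C bond-forming insertion and fixes the 3R centre independently of the remote epicatechin stereocentres.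

Step 8
Reactants: 10 (3R)-4,6-bis(benzyloxy)-3-(penta-O-benzylepicatechin-8-yl)indan-1-one
Product: 11 (4R)-5,7-bis(benzyloxy)-4-(3,5,7,3',4'-penta-O-benzylepicatechin-8-yl)-3,4-dihydrocoumarin
Conditions: mCPBA (2 equiv), NaHCO3, CH2Cl2, 0 °C → rt, dark
Reagents that add atoms: 3-chloroperoxybenzoic acid, O=C(OO)c1cccc(Cl)c1
Why: Baeyer–Villiger oxidation: the peracid adds to the C1 carbonyl to give the tetrahedral peroxy (Criegee) adduct, and the ring-fusion aryl carbon C7a shifts from carbon to the proximal peroxide oxygen with loss of 3-chlorobenzoate, as in the known conversion of 1-indanones into 3,4-dihydrocoumarins. Ring C is not closed by a cyclisation but arises by ring expansion of the five-membered carbocycle through this 1,2-aryl shift, which makes the C8a–O1 bond and the six-membered lactone in one event. No stereocentre is created, and the benzylic centre (indanone C3, lactone C4) is remote from the reacting carbonyl, not epimerisable under these conditions and carried through unchanged. The step needs aryl rather than methylene migration and oxidation of the ketone rather than of the benzyloxy-arenes: the sp2 carbon stabilises the electron-deficient migration transition state far better than the primary CH2 (the usual outcome for 1-indanones), and a bicarbonate-buffered peracid without strong acid is the reagent under which polyalkoxyarenes survive Dakin-type oxidations. The oxygen therefore enters exactly at C8a and completes the phloroglucinol pattern of ring A from a 3,5-dioxygenated acetophenone.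

Step 9
Reactants: 11 the 4-aryl-3,4-dihydrocoumarin
Product: 13 (3R,4R)-5,7-bis(benzyloxy)-3-hydroxy-4-(penta-O-benzylepicatechin-8-yl)-3,4-dihydrocoumarin (3,4-trans), via sodium lactone enolate 12 (not isolated)
Conditions: NaN(SiMe3)2, THF, −78 °C; 2-(phenylsulfonyl)-3-phenyloxaziridine, −78 °C; AcOH
Reagents that add atoms: 2-(phenylsulfonyl)-3-phenyloxaziridine, O=S(=O)(N1OC1c1ccccc1)c1ccccc1; sodium bis(trimethylsilyl)amide, C[Si](C)(C)[N-][Si](C)(C)C.[Na+] (sodium of 12 only)
Why: Electrophilic hydroxylation of the lactone enolate by the N-sulfonyloxaziridine, in which the bulky C4 aryl group shields one face of the planar enolate so that oxygen is delivered anti to it and the 3,4-trans (3R) alcohol results.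

Step 10
Reactants: 13 the trans-3-hydroxy lactone
Product: 14 (2R,3R)-3-[2,4-bis(benzyloxy)-6-hydroxyphenyl]-2-hydroxy-N-methoxy-N-methyl-3-(penta-O-benzylepicatechin-8-yl)propanamide
Conditions: MeNH(OMe)·HCl, AlMe3, CH2Cl2, 0 °C → rt; aq. HCl (0.5 M) work-up
Reagents that add atoms: N,O-dimethylhydroxylamine hydrochloride, CNOC.Cl
Why: Aminolysis of the activated aryl ester by the aluminium amide (Weinreb amide formation) opens the lactone, frees the C8a phenol and leaves C3 and C4 untouched.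

Step 11
Reactants: 15 5-bromo-1,2,3-trimethoxybenzene
Product: 16 5-bromobenzene-1,2,3-triol
Conditions: BBr3, CH2Cl2, −78 °C → rt; H2O
Reagents that add atoms: none
Why: Lewis-acid cleavage of the three aryl methyl ethers with BBr3, the bromine already sitting at the position that ordinary bromination of a pyrogallol ether would not reach.

Step 12
Reactants: 16 5-bromobenzene-1,2,3-triol
Product: 17 5-bromo-1,2,3-tris(benzyloxy)benzene
Conditions: BnBr, K2CO3, DMF, rt → 50 °C
Reagents that add atoms: benzyl bromide, BrCc1ccccc1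
Why: Williamson etherification of the three phenols gives the ring-B precursor in the same protecting group as the rest of the molecule.

Step 13
Reactants: 14 the hydroxy Weinreb amide; 17 5-bromo-1,2,3-tris(benzyloxy)benzene
Product: 19 (2R,3R)-3-[2,4-bis(benzyloxy)-6-hydroxyphenyl]-2-hydroxy-3-(penta-O-benzylepicatechin-8-yl)-1-[3,4,5-tris(benzyloxy)phenyl]propan-1-one, via 3,4,5-tris(benzyloxy)phenyllithium 18 (not isolated)
Conditions: 17, n-BuLi, THF, −78 °C; then 14 (18: 3.5 equiv), −78 → −40 °C; AcOH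
Reagents that add atoms: n-butyllithium, [Li]CCCC (lithium of 18 only)
Why: Bromine–lithium exchange followed by acyl substitution at the Weinreb amide, whose chelated tetrahedral adduct persists until the quench and stops the addition at the ketone; two equivalents of the aryllithium first deprotonate the phenol and the C2 hydroxyl, and no stereocentre is formed or enolised.

Step 14
Reactants: 19 the α-hydroxy ketone
Product: 20 (1S,2R,3R)-3-[2,4-bis(benzyloxy)-6-hydroxyphenyl]-3-(penta-O-benzylepicatechin-8-yl)-1-[3,4,5-tris(benzyloxy)phenyl]propane-1,2-diol (1,2-anti)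
Conditions: Zn(BH4)2, Et2O/THF, −30 → 0 °C; H2O
Reagents that add atoms: none
Why: Chelation-controlled hydride reduction in which zinc bridges the carbonyl oxygen and the α-hydroxyl (Cram chelate) and hydride enters from the face opposite the bulky diarylmethyl group, giving the 1,2-anti diol with the new centre 1S.

Step 15
Reactants: 20 the anti-diol phenol
Product: 21 5,7,3',4',5'-penta-O-benzylepigallocatechin-(4β→8)-3,5,7,3',4'-penta-O-benzylepicatechin (3-OH of the upper unit free; upper unit 2R,3R, 2,3-cis-3,4-trans)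
Conditions: PPh3, DIAD, THF, 0 °C → rt
Reagents that add atoms: none
Why: Intramolecular Mitsunobu etherification in which the phenol, the only acidic partner, displaces the benzylic oxyphosphonium group in a 6-exo-tet SN2 step with inversion (1S becomes flavan 2R) to give the 2,3-cis ring; attack at C3 is disfavoured by the neighbouring diarylmethine, and the 3,4,5-trioxygenated aryl ring stabilises a benzylic cation only weakly, which protects the inversion.

Step 16
Reactants: 21 the benzylated EGC-(4β→8)-EC dimer; 22 3,4,5-tris(benzyloxy)benzoic acid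
Product: 23 3-O-[3,4,5-tris(benzyloxy)benzoyl]-5,7,3',4',5'-penta-O-benzylepigallocatechin-(4β→8)-3,5,7,3',4'-penta-O-benzylepicatechin
Conditions: DCC, DMAP, CH2Cl2, rt
Reagents that add atoms: none
Why: Steglich esterification (carbodiimide activation, DMAP acyl transfer) of the only free hydroxyl, a method that reaches the hindered axial 3-hydroxyl of 4-arylflavan-3-ols.

Step 17
Reactants: 24 (−)-epigallocatechin
Product: 25 5,7,3',4',5'-penta-O-benzyl-(−)-epigallocatechin
Conditions: BnBr, K2CO3, DMF, 0 °C → rt, under argon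
Reagents that add atoms: benzyl bromide, BrCc1ccccc1
Why: Williamson etherification of the five phenols only, run under inert gas because the free pyrogallol ring is air-sensitive in base.

Step 18
Reactants: 25 5,7,3',4',5'-penta-O-benzyl-(−)-epigallocatechin
Product: 26 8-bromo-5,7,3',4',5'-penta-O-benzylepigallocatechin
Conditions: NBS, CH2Cl2, −78 → 0 °C
Reagents that add atoms: N-bromosuccinimide, O=C1CCC(=O)N1Br
Why: Electrophilic aromatic bromination at C8 of ring A as in step 3; the bromine later blocks the nucleophilic position of the electrophilic partner.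

Step 19
Reactants: 26 8-bromo-5,7,3',4',5'-penta-O-benzylepigallocatechin
Product: 27 8-bromo-4β-(2-ethoxyethoxy)-5,7,3',4',5'-penta-O-benzylepigallocatechin
Conditions: DDQ, EtOCH2CH2OH, CH2Cl2, rt
Reagents that add atoms: 2-ethoxyethanol, CCOCCO
Why: DDQ-mediated benzylic oxidation in which hydride abstraction from C4 gives the ring-A-stabilised cation (quinone methide) and the alcohol adds anti to the α-oriented 2-aryl and 3-hydroxyl groups to give the 4β ether.

Step 20
Reactants: 27 the capped monomeric electrophile; 25 5,7,3',4',5'-penta-O-benzyl-(−)-epigallocatechin (3 equiv)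
Product: 28 8-bromo-5,7,3',4',5'-penta-O-benzylepigallocatechin-(4β→8)-5,7,3',4',5'-penta-O-benzylepigallocatechin
Conditions: TMSOTf (cat.), CH2Cl2, −78 °C; Et3N quench
Reagents that add atoms: none
Why: Lewis-acid-promoted flavan-4-yl cation coupling (Friedel–Crafts alkylation) in which the C4 ether ionises and C8 of the nucleophile attacks the 2,3-cis cation from the β face, anti to the 2-aryl and 3-hydroxyl groups, giving the 4β→8 bond, while the bromine on C8 of the electrophile excludes self-condensation.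

Step 21
Reactants: 28 the capped dimer
Product: 29 8-bromo-5,7,3',4',5'-penta-O-benzylepigallocatechin-(4β→8)-4β-(2-ethoxyethoxy)-5,7,3',4',5'-penta-O-benzylepigallocatechin
Conditions: DDQ, EtOCH2CH2OH, CH2Cl2, rt
Reagents that add atoms: 2-ethoxyethanol, CCOCCO
Why: DDQ benzylic oxidation as in step 19, directed to the C4 methylene of the lower unit because the interflavan methine is buried between two ortho-disubstituted aryl rings, the alcohol again adding trans to the 3-hydroxyl.

Step 22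
Reactants: 29 the capped dimeric electrophile; 23 the galloylated dimer (1.5 equiv)
Product: 30 fully protected tetramer
Conditions: TMSOTf, CH2Cl2, −78 → −40 °C; Et3N quench
Reagents that add atoms: none
Why: Lewis-acid-promoted flavan-4-yl cation coupling in which C8 of the galloylated unit, the most accessible nucleophilic position (both C6 positions lie between two benzyloxy groups), attacks the cation from the β face anti to its 2-aryl and 3-hydroxyl groups, and the bromine cap stops chain growth.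

Step 23
Reactants: 30 the protected tetramer
Product: 31 CNP0305998.1
Conditions: H2 (1 atm), Pd(OH)2/C, NaOAc, THF/MeOH/H2O, rt
Reagents that add atoms: none
Why: Catalytic hydrogenolysis removes the 23 benzyl ethers and the aryl bromide in one operation, the acetate buffer taking up HBr so that the acid-labile interflavan bonds and the gallate ester are kept.

**Compound list**

1 | (−)-epicatechin, (2R,3R) | O[C@@H]1Cc2c(O)cc(O)cc2O[C@@H]1c1ccc(O)c(O)c1 | starting material
2 | 5,7,3',4'-tetra-O-benzyl-(−)-epicatechin | O[C@@H]1Cc2c(OCc3ccccc3)cc(OCc3ccccc3)cc2O[C@@H]1c1ccc(OCc2ccccc2)c(OCc2ccccc2)c1 | intermediate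
3 | 3,5,7,3',4'-penta-O-benzyl-(−)-epicatechin | c1ccccc1CO[C@@H]1Cc2c(OCc3ccccc3)cc(OCc3ccccc3)cc2O[C@@H]1c1ccc(OCc2ccccc2)c(OCc2ccccc2)c1 | intermediate
4 | 8-bromo-3,5,7,3',4'-penta-O-benzylepicatechin | Brc1c(OCc7ccccc7)cc(OCc7ccccc7)c2c1O[C@H](c1ccc(OCc7ccccc7)c(OCc7ccccc7)c1)[C@H](OCc7ccccc7)C2 | intermediate
5 | 8-lithio-3,5,7,3',4'-penta-O-benzylepicatechin | [Li]c1c(OCc7ccccc7)cc(OCc7ccccc7)c2c1O[C@H](c1ccc(OCc7ccccc7)c(OCc7ccccc7)c1)[C@H](OCc7ccccc7)C2 | intermediate (not isolated)
6 | 3,5,7,3',4'-penta-O-benzylepicatechin-8-carbaldehyde | O=Cc1c(OCc7ccccc7)cc(OCc7ccccc7)c2c1O[C@H](c1ccc(OCc7ccccc7)c(OCc7ccccc7)c1)[C@H](OCc7ccccc7)C2 | intermediate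
7 | 3',5'-bis(benzyloxy)acetophenone | CC(=O)c1cc(OCc2ccccc2)cc(OCc2ccccc2)c1 | starting material
8 | 2'-bromo-3',5'-bis(benzyloxy)acetophenone | CC(=O)c1cc(OCc2ccccc2)cc(OCc2ccccc2)c1Br | intermediate
9 | (E)-1-[2-bromo-3,5-bis(benzyloxy)phenyl]-3-(penta-O-benzylepicatechin-8-yl)prop-2-en-1-one | O=C(/C=C/c2c(OCc7ccccc7)cc(OCc7ccccc7)c3c2O[C@H](c2ccc(OCc7ccccc7)c(OCc7ccccc7)c2)[C@H](OCc7ccccc7)C3)c1cc(OCc4ccccc4)cc(OCc4ccccc4)c1Br | intermediate
10 | (3R)-4,6-bis(benzyloxy)-3-(penta-O-benzylepicatechin-8-yl)indan-1-one | O=C1C[C@@H](c2c(OCc7ccccc7)cc(OCc7ccccc7)c3c2O[C@H](c2ccc(OCc7ccccc7)c(OCc7ccccc7)c2)[C@H](OCc7ccccc7)C3)c2c(OCc7ccccc7)cc(OCc7ccccc7)cc21 | intermediate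
11 | (4R)-5,7-bis(benzyloxy)-4-(penta-O-benzylepicatechin-8-yl)-3,4-dihydrocoumarin | O=C1C[C@@H](c2c(OCc7ccccc7)cc(OCc7ccccc7)c3c2O[C@H](c2ccc(OCc7ccccc7)c(OCc7ccccc7)c2)[C@H](OCc7ccccc7)C3)c2c(OCc7ccccc7)cc(OCc7ccccc7)cc2O1 | intermediate
12 | sodium enolate of lactone 11 | [Na+].[O-]C1=C[C@@H](c2c(OCc7ccccc7)cc(OCc7ccccc7)c3c2O[C@H](c2ccc(OCc7ccccc7)c(OCc7ccccc7)c2)[C@H](OCc7ccccc7)C3)c2c(OCc7ccccc7)cc(OCc7ccccc7)cc2O1 | intermediate (not isolated)
13 | (3R,4R)-5,7-bis(benzyloxy)-3-hydroxy-4-(penta-O-benzylepicatechin-8-yl)-3,4-dihydrocoumarin (trans) | O=C1[C@H](O)[C@@H](c2c(OCc7ccccc7)cc(OCc7ccccc7)c3c2O[C@H](c2ccc(OCc7ccccc7)c(OCc7ccccc7)c2)[C@H](OCc7ccccc7)C3)c2c(OCc7ccccc7)cc(OCc7ccccc7)cc2O1 | intermediate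
14 | (2R,3R)-3-[2,4-bis(benzyloxy)-6-hydroxyphenyl]-2-hydroxy-N-methoxy-N-methyl-3-(penta-O-benzylepicatechin-8-yl)propanamide | CON(C)C(=O)[C@H](O)[C@@H](c2c(OCc7ccccc7)cc(OCc7ccccc7)c3c2O[C@H](c2ccc(OCc7ccccc7)c(OCc7ccccc7)c2)[C@H](OCc7ccccc7)C3)c2c(OCc7ccccc7)cc(OCc7ccccc7)cc2O | intermediate
15 | 5-bromo-1,2,3-trimethoxybenzene | COc1cc(Br)cc(OC)c1OC | starting material
16 | 5-bromobenzene-1,2,3-triol | Oc1cc(Br)cc(O)c1O | intermediate
17 | 5-bromo-1,2,3-tris(benzyloxy)benzene | Brc1cc(OCc2ccccc2)c(OCc2ccccc2)c(OCc2ccccc2)c1 | intermediate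
18 | 3,4,5-tris(benzyloxy)phenyllithium | [Li]c1cc(OCc2ccccc2)c(OCc2ccccc2)c(OCc2ccccc2)c1 | intermediate (not isolated)
19 | (2R,3R)-3-[2,4-bis(benzyloxy)-6-hydroxyphenyl]-2-hydroxy-3-(penta-O-benzylepicatechin-8-yl)-1-[3,4,5-tris(benzyloxy)phenyl]propan-1-one | O=C(c1cc(OCc4ccccc4)c(OCc4ccccc4)c(OCc4ccccc4)c1)[C@H](O)[C@@H](c2c(OCc7ccccc7)cc(OCc7ccccc7)c3c2O[C@H](c2ccc(OCc7ccccc7)c(OCc7ccccc7)c2)[C@H](OCc7ccccc7)C3)c2c(OCc7ccccc7)cc(OCc7ccccc7)cc2O | intermediate
20 | (1S,2R,3R)-3-[2,4-bis(benzyloxy)-6-hydroxyphenyl]-3-(penta-O-benzylepicatechin-8-yl)-1-[3,4,5-tris(benzyloxy)phenyl]propane-1,2-diol (1,2-anti) | O[C@@H](c1cc(OCc4ccccc4)c(OCc4ccccc4)c(OCc4ccccc4)c1)[C@H](O)[C@@H](c2c(OCc7ccccc7)cc(OCc7ccccc7)c3c2O[C@H](c2ccc(OCc7ccccc7)c(OCc7ccccc7)c2)[C@H](OCc7ccccc7)C3)c2c(OCc7ccccc7)cc(OCc7ccccc7)cc2O | intermediate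
21 | 5,7,3',4',5'-penta-O-benzylepigallocatechin-(4β→8)-3,5,7,3',4'-penta-O-benzylepicatechin | O[C@@H]1[C@@H](c2c(OCc7ccccc7)cc(OCc7ccccc7)c3c2O[C@H](c2ccc(OCc7ccccc7)c(OCc7ccccc7)c2)[C@H](OCc7ccccc7)C3)c2c(OCc7ccccc7)cc(OCc7ccccc7)cc2O[C@@H]1c1cc(OCc4ccccc4)c(OCc4ccccc4)c(OCc4ccccc4)c1 | intermediate
22 | 3,4,5-tris(benzyloxy)benzoic acid | OC(=O)c1cc(OCc2ccccc2)c(OCc2ccccc2)c(OCc2ccccc2)c1 | starting material
23 | 3-O-[3,4,5-tris(benzyloxy)benzoyl] ester of 21 | O=C(O[C@@H]1[C@@H](c2c(OCc7ccccc7)cc(OCc7ccccc7)c3c2O[C@H](c2ccc(OCc7ccccc7)c(OCc7ccccc7)c2)[C@H](OCc7ccccc7)C3)c2c(OCc7ccccc7)cc(OCc7ccccc7)cc2O[C@@H]1c1cc(OCc4ccccc4)c(OCc4ccccc4)c(OCc4ccccc4)c1)c1cc(OCc4ccccc4)c(OCc4ccccc4)c(OCc4ccccc4)c1 | intermediate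
24 | (−)-epigallocatechin, (2R,3R) | O[C@@H]1Cc2c(O)cc(O)cc2O[C@@H]1c1cc(O)c(O)c(O)c1 | starting material
25 | 5,7,3',4',5'-penta-O-benzyl-(−)-epigallocatechin | O[C@@H]1Cc2c(OCc3ccccc3)cc(OCc3ccccc3)cc2O[C@@H]1c1cc(OCc2ccccc2)c(OCc2ccccc2)c(OCc2ccccc2)c1 | intermediate
26 | 8-bromo-5,7,3',4',5'-penta-O-benzylepigallocatechin | O[C@@H]1Cc2c(OCc3ccccc3)cc(OCc3ccccc3)c(Br)c2O[C@@H]1c1cc(OCc2ccccc2)c(OCc2ccccc2)c(OCc2ccccc2)c1 | intermediate
27 | 8-bromo-4β-(2-ethoxyethoxy)-5,7,3',4',5'-penta-O-benzylepigallocatechin | CCOCCO[C@H]1c2c(OCc3ccccc3)cc(OCc3ccccc3)c(Br)c2O[C@H](c2cc(OCc3ccccc3)c(OCc3ccccc3)c(OCc3ccccc3)c2)[C@@H]1O | intermediate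
28 | 8-bromo-penta-O-benzylepigallocatechin-(4β→8)-penta-O-benzylepigallocatechin | O[C@@H]1Cc2c(OCc5ccccc5)cc(OCc5ccccc5)c([C@H]3c4c(OCc5ccccc5)cc(OCc5ccccc5)c(Br)c4O[C@H](c4cc(OCc5ccccc5)c(OCc5ccccc5)c(OCc5ccccc5)c4)[C@@H]3O)c2O[C@@H]1c1cc(OCc5ccccc5)c(OCc5ccccc5)c(OCc5ccccc5)c1 | intermediate
29 | 28 carrying a 4β-(2-ethoxyethoxy) group on the lower unit | CCOCCO[C@H]1c2c(OCc5ccccc5)cc(OCc5ccccc5)c([C@H]3c4c(OCc5ccccc5)cc(OCc5ccccc5)c(Br)c4O[C@H](c4cc(OCc5ccccc5)c(OCc5ccccc5)c(OCc5ccccc5)c4)[C@@H]3O)c2O[C@H](c2cc(OCc5ccccc5)c(OCc5ccccc5)c(OCc5ccccc5)c2)[C@@H]1O | intermediate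
30 | protected tetramer (23 benzyl groups, bromine on C8 of the top unit) | O=C(O[C@@H]1[C@@H](c2c(OCc7ccccc7)cc(OCc7ccccc7)c3c2O[C@H](c2ccc(OCc7ccccc7)c(OCc7ccccc7)c2)[C@H](OCc7ccccc7)C3)c2c(OCc8ccccc8)cc(OCc8ccccc8)c([C@H]3c4c(OCc8ccccc8)cc(OCc8ccccc8)c([C@H]5c6c(OCc8ccccc8)cc(OCc8ccccc8)c(Br)c6O[C@H](c6cc(OCc8ccccc8)c(OCc8ccccc8)c(OCc8ccccc8)c6)[C@@H]5O)c4O[C@H](c4cc(OCc8ccccc8)c(OCc8ccccc8)c(OCc8ccccc8)c4)[C@@H]3O)c2O[C@@H]1c1cc(OCc8ccccc8)c(OCc8ccccc8)c(OCc8ccccc8)c1)c1cc(OCc8ccccc8)c(OCc8ccccc8)c(OCc8ccccc8)c1 | intermediate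
31 | target | O=C(O[C@@H]1[C@@H](c2c(O)cc(O)c3c2O[C@H](c2ccc(O)c(O)c2)[C@H](O)C3)c2c(O)cc(O)c([C@H]3c4c(O)cc(O)c([C@H]5c6c(O)cc(O)cc6O[C@H](c6cc(O)c(O)c(O)c6)[C@@H]5O)c4O[C@H](c4cc(O)c(O)c(O)c4)[C@@H]3O)c2O[C@@H]1c1cc(O)c(O)c(O)c1)c1cc(O)c(O)c(O)c1 | target

**Step count and risks**

Total: 23 steps. Longest linear sequence: 15 steps (1, 2, 3, 4, 6, 7, 8, 9, 10, 13, 14, 15, 16, 22, 23).

Steps most likely to fail:

1. Step 8. The oxygen insertion into the hindered, conjugated ketone may be slow, so that electrophilic oxidation of the benzyloxy-substituted rings, or migration of the methylene carbon, competes. Fallback from 6, returning at 11: Knoevenagel–Doebner condensation of 6 with malonic acid (pyridine, piperidine, 90 °C) should give (E)-3-(3,5,7,3',4'-penta-O-benzylepicatechin-8-yl)acrylic acid F1. Acid-mediated hydroarylation and lactonisation of F1 with purchased 3,5-bis(benzyloxy)phenol (TFA, CH2Cl2, rt) then builds the lactone by Friedel–Crafts attack of the phenol on the ring-A-stabilised benzylic cation, the third oxygen of ring A coming from the phenol. This gives 11 together with its C4 epimer; the two are diastereomers and are separated by chromatography, so catalyst control of C4 is given up.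

2. Step 7. Oxidative addition and insertion at the doubly ortho-substituted arylpalladium may be slow, which would let hydrodebromination take over or erode the facial selectivity. Fallback from 8 and 6, returning at 10: Miyaura borylation of 8 (B2pin2, Pd(dppf)Cl2, KOAc, dioxane, 90 °C) should give 1-[3,5-bis(benzyloxy)-2-(4,4,5,5-tetramethyl-1,3,2-dioxaborolan-2-yl)phenyl]ethanone F2. Claisen–Schmidt condensation with 6 then gives the (E)-2'-boryl chalcone F3. Rhodium-catalysed asymmetric intramolecular 1,4-addition of F3 ([Rh(C2H4)2Cl]2, MonoPhos antipode chosen as in the remark, aq. K3PO4, toluene, 80 °C) closes the same C3–C3a bond to 10 by transmetalation instead of oxidative addition.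

3. Step 15. The benzylic oxyphosphonium ion may ionise, losing the inversion and drifting to the all-trans ring, or the C3 hydroxyl may be activated instead, leading to an epoxide or a five-membered ether. Fallback from 20, returning at 21: the diol is converted with HC(OEt)3 and pyridinium p-toluenesulfonate in CH2Cl2 into the cyclic 2-ethoxy-1,3-dioxolane (orthoformate) of the 1,2-diol F4. Warming F4 with the same acid (ClCH2CH2Cl, 60 °C) generates the dioxolan-2-ylium ion, which the phenol opens at the benzylic carbon with inversion to give the 3-O-formate of 21 F5. Methanolysis (K2CO3, MeOH, 0 °C) returns 21.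

Further compounds
F1 | step 8 | (E)-3-(3,5,7,3',4'-penta-O-benzylepicatechin-8-yl)acrylic acid | OC(=O)/C=C/c1c(OCc7ccccc7)cc(OCc7ccccc7)c2c1O[C@H](c1ccc(OCc7ccccc7)c(OCc7ccccc7)c1)[C@H](OCc7ccccc7)C2
F2 | step 7 | 1-[3,5-bis(benzyloxy)-2-(4,4,5,5-tetramethyl-1,3,2-dioxaborolan-2-yl)phenyl]ethanone | CC(=O)c1cc(OCc2ccccc2)cc(OCc2ccccc2)c1B5OC(C)(C)C(C)(C)O5
F3 | step 7 | (E)-1-[3,5-bis(benzyloxy)-2-(4,4,5,5-tetramethyl-1,3,2-dioxaborolan-2-yl)phenyl]-3-(penta-O-benzylepicatechin-8-yl)prop-2-en-1-one | O=C(/C=C/c2c(OCc7ccccc7)cc(OCc7ccccc7)c3c2O[C@H](c2ccc(OCc7ccccc7)c(OCc7ccccc7)c2)[C@H](OCc7ccccc7)C3)c1cc(OCc4ccccc4)cc(OCc4ccccc4)c1B5OC(C)(C)C(C)(C)O5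
F4 | step 15 | cyclic 2-ethoxy-1,3-dioxolane (orthoformate) of diol 20 | CCOC1O[C@@H](c2cc(OCc4ccccc4)c(OCc4ccccc4)c(OCc4ccccc4)c2)[C@H](O1)[C@@H](c2c(OCc7ccccc7)cc(OCc7ccccc7)c3c2O[C@H](c2ccc(OCc7ccccc7)c(OCc7ccccc7)c2)[C@H](OCc7ccccc7)C3)c2c(OCc7ccccc7)cc(OCc7ccccc7)cc2O
F5 | step 15 | 3-O-formate of 21 | O=CO[C@@H]1[C@@H](c2c(OCc7ccccc7)cc(OCc7ccccc7)c3c2O[C@H](c2ccc(OCc7ccccc7)c(OCc7ccccc7)c2)[C@H](OCc7ccccc7)C3)c2c(OCc7ccccc7)cc(OCc7ccccc7)cc2O[C@@H]1c1cc(OCc4ccccc4)c(OCc4ccccc4)c(OCc4ccccc4)c1
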